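**Retrosynthetic overview**
1. Target 10 ⇐ chelation-controlled cleavage of the peri 5-OMe of 5,7,8,2',5'-pentamethoxyflavone 9.
2. Pyranone ring C (the only ring built, formed last) ⇐ oxidative O1–C2 cyclisation of 2'-hydroxychalcone 7.
3. Chalcone 7 ⇐ intermolecular Claisen–Schmidt aldol condensation (key C–C bond) of acetophenone 4 with 2,5-dimethoxybenzaldehyde 5.
4. Acetophenone 4 ⇐ Friedel–Crafts acetylation with ortho-demethylation of 1,2,3,5-tetramethoxybenzene 2 ⇐ 3,4,5-trimethoxyphenol 1.
5. Rings A and B are bought intact.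

Assumption: the target has no stereocentre, so no enantiocontrol is needed; the only stereo-elements on the route (E-alkene of 7, racemic centres of 6 and 8) are erased before the end.

**Step 1**
Reactants: 1 3,4,5-trimethoxyphenol
Product: 2 1,2,3,5-tetramethoxybenzene
Conditions: MeI (1.5 equiv), K2CO3 (2 equiv), acetone, reflux, 12 h
Reagents that add atoms: iodomethane, CI
Why: Williamson ether synthesis — the phenoxide is the only nucleophile and SN2 methylation on MeI is clean.

**Step 2**
Reactants: 2 1,2,3,5-tetramethoxybenzene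
Product: 4 2-hydroxy-3,4,6-trimethoxyacetophenone, via 2,3,4,6-tetramethoxyacetophenone 3 (not isolated)
Conditions: AcCl (1.2 equiv), AlCl3 (2.5 equiv), Et2O, 0 °C → rt, 24 h; then ice/aq HCl
Reagents that add atoms: acetyl chloride, CC(Cl)=O
Why: Friedel–Crafts acylation occurs at the only type of free position (C4/C6 are equivalent), and the AlCl3–ketone chelate then cleaves the more crowded ortho-methoxy (the one flanked by a second OMe) in a classical selective ortho-demethylation that gives the hydrogen-bonded phenol.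

**Step 3**
Reactants: 4 2-hydroxy-3,4,6-trimethoxyacetophenone; 5 2,5-dimethoxybenzaldehyde
Product: 7 (E)-3-(2,5-dimethoxyphenyl)-1-(2-hydroxy-3,4,6-trimethoxyphenyl)prop-2-en-1-one, via aldol adduct 6 (not isolated)
Conditions: KOH (50% aq, 10 equiv), EtOH, rt, 48 h; then cold aq HCl to pH 3
Reagents that add atoms: none
Why: Claisen–Schmidt (crossed aldol) condensation — the aldehyde cannot enolise, the methyl ketone is the only enolisable partner, and E1cB dehydration of racemic 6 gives the conjugated E-enone (any flavanone formed on acidification is carried into step 4, where it converges on 9).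

**Step 4**
Reactants: 7 (E)-3-(2,5-dimethoxyphenyl)-1-(2-hydroxy-3,4,6-trimethoxyphenyl)prop-2-en-1-one
Product: 9 2-(2,5-dimethoxyphenyl)-5,7,8-trimethoxy-4H-chromen-4-one, via flavanone 8 (not isolated)
Conditions: I2 (10 mol%), DMSO, 130 °C, 2 h; then aq Na2S2O3
Reagents that add atoms: none
Why: I2/DMSO oxidative cyclisation — intramolecular oxa-Michael addition of the 2'-OH gives the racemic flavanone, which iodine dehydrogenates to the flavone while DMSO re-oxidises HI; the 6'-OMe cannot cyclise, so only the 5,7,8-pattern forms.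

**Step 5**
Reactants: 9 2-(2,5-dimethoxyphenyl)-5,7,8-trimethoxy-4H-chromen-4-one
Product: 10 2-(2,5-dimethoxyphenyl)-5-hydroxy-7,8-dimethoxy-4H-chromen-4-one (5-hydroxy-7,8,2',5'-tetramethoxyflavone)
Conditions: BCl3 (1 M in CH2Cl2, 2 equiv), CH2Cl2, −78 → 0 °C, 2 h; then H2O/aq NaHCO3
Reagents that add atoms: none
Why: Chelation-controlled Lewis-acid ether cleavage — BCl3 bridges the C4 carbonyl and the peri 5-OMe in a six-membered chelate, so only that methyl is lost at low temperature, and the aprotic conditions exclude Wessely–Moser isomerisation.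

**Compound list**
1 | 3,4,5-trimethoxyphenol | COc1cc(O)cc(OC)c1OC | starting material
2 | 1,2,3,5-tetramethoxybenzene | COc1cc(OC)c(OC)c(OC)c1 | intermediate
3 | 2,3,4,6-tetramethoxyacetophenone | CC(=O)c1c(OC)cc(OC)c(OC)c1OC | intermediate (not isolated)
4 | 2-hydroxy-3,4,6-trimethoxyacetophenone | CC(=O)c1c(OC)cc(OC)c(OC)c1O | intermediate
5 | 2,5-dimethoxybenzaldehyde | COc1ccc(OC)c(C=O)c1 | starting material
6 | 3-(2,5-dimethoxyphenyl)-3-hydroxy-1-(2-hydroxy-3,4,6-trimethoxyphenyl)propan-1-one (aldol adduct, racemic) | COc1ccc(OC)c(C(O)CC(=O)c2c(OC)cc(OC)c(OC)c2O)c1 | intermediate (not isolated)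
7 | (E)-3-(2,5-dimethoxyphenyl)-1-(2-hydroxy-3,4,6-trimethoxyphenyl)prop-2-en-1-one | COc1ccc(OC)c(/C=C/C(=O)c2c(OC)cc(OC)c(OC)c2O)c1 | intermediate
8 | 2-(2,5-dimethoxyphenyl)-5,7,8-trimethoxychroman-4-one (flavanone, racemic) | COc1ccc(OC)c(C2CC(=O)c3c(OC)cc(OC)c(OC)c3O2)c1 | intermediate (not isolated)
9 | 2-(2,5-dimethoxyphenyl)-5,7,8-trimethoxy-4H-chromen-4-one | COc1ccc(OC)c(-c2cc(=O)c3c(OC)cc(OC)c(OC)c3o2)c1 | intermediate
10 | 2-(2,5-dimethoxyphenyl)-5-hydroxy-7,8-dimethoxy-4H-chromen-4-one | COc1ccc(OC)c(-c2cc(=O)c3c(O)cc(OC)c(OC)c3o2)c1 | target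

**Totals**
Total step count: 5. Longest linear sequence: 5 steps (1 → 2 → 4 → 7 → 9 → 10).

**Three steps most likely to fail**

Step 2 (one-pot acylation and regioselective demethylation; risk of over-demethylation or the isomeric phenol). The identity of 4 is checked by NOE: its single ring proton sits between two OMe groups. The fallback sets out from 1 and comes back at 4. Phenol 1 is C-acetylated ortho to its OH with AcOH/BF3·OEt2 at 85 °C; the two ortho positions are equivalent, so there is no regiochemical question. This gives 6-hydroxy-2,3,4-trimethoxyacetophenone F1. O-Methylation (MeI, K2CO3, DMF, 50 °C) gives compound 3, now isolated and purified. A separate, stoichiometrically controlled cleavage with BCl3 (1.1 equiv, CH2Cl2, −78 → 0 °C) then removes the crowded 2-methyl and gives 4.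

Step 3 (aldol condensation of a di-ortho-substituted, electron-rich ketone; risk of slow or incomplete conversion). The fallback sets out from 4 and comes back at 9, bypassing 7 and step 4. The dianion of 4 (LiHMDS, 3.5 equiv, THF, −78 °C) undergoes an intermolecular crossed Claisen condensation with commercial methyl 2,5-dimethoxybenzoate (−78 °C → rt). This gives 1-(2,5-dimethoxyphenyl)-3-(2-hydroxy-3,4,6-trimethoxyphenyl)propane-1,3-dione F2. Cyclodehydration (cat. H2SO4, AcOH, 90 °C, 1 h) then gives 9.

Step 5 (mono-demethylation; risk of competing loss of the 8- or 2'-methyl). The fallback sets out from 9 and comes back at 10, moving the selectivity from ether cleavage to ether formation. All five methyl ethers are cleaved with excess BBr3 (CH2Cl2, −78 °C → rt) to give 2-(2,5-dihydroxyphenyl)-5,7,8-trihydroxy-4H-chromen-4-one F3. Re-methylation under argon with Me2SO4 (4.2 equiv) and K2CO3 in refluxing acetone then alkylates the four free phenols. The 5-OH, hydrogen-bonded to the C4 carbonyl, is the least reactive and stays free, giving 10.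

**Further compounds**
F1 | step 2 | 6-hydroxy-2,3,4-trimethoxyacetophenone | CC(=O)c1c(O)cc(OC)c(OC)c1OC
F2 | step 3 | 1-(2,5-dimethoxyphenyl)-3-(2-hydroxy-3,4,6-trimethoxyphenyl)propane-1,3-dione | COc1ccc(OC)c(C(=O)CC(=O)c2c(OC)cc(OC)c(OC)c2O)c1
F3 | step 5 | 2-(2,5-dihydroxyphenyl)-5,7,8-trihydroxy-4H-chromen-4-one | Oc1ccc(O)c(-c2cc(=O)c3c(O)cc(O)c(O)c3o2)c1
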